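**Retr​osynthetic overview**
1. Resacetophenone 1 + 2-methylbut-3-en-2-ol 2 ⇒ prenyl ketone 3: the C6–prenyl bond is disconnected as a prenyltransferase-like Friedel–Crafts prenylation.
2. 4-Hydroxybenzaldehyde 4 + prenal diethyl acetal 5 ⇒ chromene aldehyde 7: the O–CMe2 bond of the 2H-pyran is disconnected to o-quinone methide 6. This ring is formed first, by oxa-6π electrocyclisation.
3. 3 + 7 ⇒ chalcone 8: Cα=Cβ disconnection (Claisen–Schmidt), no protecting groups.
4. 8 ⇒ Dinklagin A 9: the O1–C2 bond of the pyranone is formed last, by a catalyst-controlled, chalcone-isomerase-like 6-endo oxa-Michael addition on the unprotected chalcone, which sets C2 (S) directly.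

The thiourea pseudo-enantiomer in step 4 is the one that gives the (2S) sense. This is checked by CD (2S flavanones: positive n→π* band near 330 nm, negative π→π* band near 290–310 nm).

**Route**

Step 1
Reactants: 1 2,4-dihydroxyacetophenone; 2 2-methylbut-3-en-2-ol
Product: 3 1-[2,4-dihydroxy-5-(3-methylbut-2-en-1-yl)phenyl]ethan-1-one
Conditions: BF3·OEt2 (0.3 equiv), dioxane, 20 °C, 4 h
Reagents that add atoms: none
Why: Friedel–Crafts C-prenylation, in which BF3 ionises the tertiary allylic alcohol and the dimethylallyl electrophile attacks through its primary terminus at C5 (ortho to 4-OH, para to 2-OH, less hindered than C3 between the two oxygens), as a prenyltransferase does; 3 is separated by chromatography from the 3-prenyl isomer and the chroman (about 30% expected, 1 recovered).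

Step 2
Reactants: 4 4-hydroxybenzaldehyde; 5 1,1-diethoxy-3-methylbut-2-ene (prenal diethyl acetal)
Product: 7 2,2-dimethyl-2H-chromene-6-carbaldehyde, via o-quinone methide 6 (not isolated)
Conditions: 3-picoline (0.25 equiv), p-xylene, 140 °C, EtOH distilled off, 24 h; dilute HCl wash
Reagents that add atoms: none
Why: Phenol–enal acetal chromenylation (formal [3+3] annulation), in which ortho-alkenylation of the phenol with loss of two ethanol gives o-quinone methide 6 and this closes by oxa-6π electrocyclisation, the ring closure assumed for natural 2,2-dimethylchromenes; the method suits electron-poor para-substituted phenols and both ortho positions of 4 are equivalent.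

Step 3
Reactants: 3 1-[2,4-dihydroxy-5-(3-methylbut-2-en-1-yl)phenyl]ethan-1-one; 7 2,2-dimethyl-2H-chromene-6-carbaldehyde
Product: 8 (E)-1-[2,4-dihydroxy-5-(3-methylbut-2-en-1-yl)phenyl]-3-(2,2-dimethyl-2H-chromen-6-yl)prop-2-en-1-one
Conditions: KOH (50% aq, 10 equiv), EtOH, 0 °C to rt, 48 h, Ar; then cold 1 M HCl to pH 5
Reagents that add atoms: none
Why: Claisen–Schmidt aldol condensation with E1cB dehydration to the (E)-enone, in which the non-enolisable, non-phenolic aldehyde 7 reacts cleanly with the enolate of the phenoxide of 3, the strong base holds the product as the open-chain phenoxide, and prenyl and chromene groups are inert to base.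

Step 4
Reactants: 8 (E)-1-[2,4-dihydroxy-5-(3-methylbut-2-en-1-yl)phenyl]-3-(2,2-dimethyl-2H-chromen-6-yl)prop-2-en-1-one
Product: 9 Dinklagin A, (2S)-7-hydroxy-6-(3-methylbut-2-en-1-yl)-2-(2,2-dimethyl-2H-chromen-6-yl)-2,3-dihydro-4H-chromen-4-one
Conditions: 9-amino(9-deoxy)-epi-quinine or -epi-quinidine 3,5-bis(trifluoromethyl)phenyl thiourea (20 mol %, pseudo-enantiomer chosen for the 2S configuration), toluene, 4 Å MS, 30 °C, 72 h; neutral silica, recrystallise
Reagents that add atoms: none
Why: Proposed new method: enantioselective intramolecular 6-endo-trig oxa-Michael addition on an unactivated, unprotected 2'-hydroxychalcone, in which the thiourea hydrogen-bonds the s-cis enone carbonyl while the quinuclidine nitrogen takes the proton of the 2'-OH and returns it to Cα, so that the chiral pocket selects the Cβ face that gives (2S) (the role chalcone isomerase plays); the neutral equilibrium of 6'-deoxychalcones lies on the flavanone side, and the closest known reaction is the cinchona-thiourea-catalysed oxa-Michael cyclisation of α-ester-activated 2'-hydroxychalcones.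

**Compound list**
1 | 2,4-dihydroxyacetophenone | CC(=O)c1ccc(O)cc1O | starting material
2 | 2-methylbut-3-en-2-ol | CC(C)(O)C=C | starting material
3 | 1-[2,4-dihydroxy-5-(3-methylbut-2-en-1-yl)phenyl]ethan-1-one | CC(=O)c1cc(CC=C(C)C)c(O)cc1O | intermediate
4 | 4-hydroxybenzaldehyde | O=Cc1ccc(O)cc1 | starting material
5 | 1,1-diethoxy-3-methylbut-2-ene | CCOC(OCC)C=C(C)C | starting material
6 | 3-(3-methylbut-2-en-1-ylidene)-4-oxocyclohexa-1,5-diene-1-carbaldehyde (o-quinone methide) | CC(C)=CC=C1C=C(C=O)C=CC1=O | intermediate
7 | 2,2-dimethyl-2H-chromene-6-carbaldehyde | CC1(C)C=Cc2cc(C=O)ccc2O1 | intermediate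
8 | (E)-1-[2,4-dihydroxy-5-(3-methylbut-2-en-1-yl)phenyl]-3-(2,2-dimethyl-2H-chromen-6-yl)prop-2-en-1-one | CC(C)=CCc1cc(C(=O)/C=C/c2ccc3OC(C)(C)C=Cc3c2)c(O)cc1O | intermediate
9 | Dinklagin A, (2S)-7-hydroxy-6-(3-methylbut-2-en-1-yl)-2-(2,2-dimethyl-2H-chromen-6-yl)-2,3-dihydro-4H-chromen-4-one | CC(C)=CCc1cc2c(cc1O)O[C@H](c1ccc3c(c1)C=CC(C)(C)O3)CC2=O | target

**Step count**
Total steps: 4. Longest linear sequence: 3 (1 → 3 → 8 → 9, or 4 → 7 → 8 → 9).

**Steps most likely to fail and fallbacks**

Step 4 (enantioselective cyclisation). The free 4'-OH can tie up the amine of the catalyst, the electron-rich B ring slows the addition, and retro-oxa-Michael can erode the ee. The fallback sets out from chalcone 8. It is cyclised under thermodynamic control (NaOAc, EtOH, reflux) to the racemic flavanone (±)-7-hydroxy-6-(3-methylbut-2-en-1-yl)-2-(2,2-dimethyl-2H-chromen-6-yl)chroman-4-one F1. F1 is resolved by preparative SFC on an amylose tris(3,5-dimethylphenylcarbamate) phase (CO2/MeOH), which comes back to the route at 9. The (2R) antipode is re-equilibrated through 8 with base and recycled.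

Step 1 (C5 prenylation). The yield is low, and the 3-prenyl isomer, diprenylation and acid cyclisation to the chroman compete. The fallback sets out from 1. The non-chelated 4-OH is O-alkylated with prenyl bromide (K2CO3, acetone, reflux) to 1-[2-hydroxy-4-(3-methylbut-2-en-1-yloxy)phenyl]ethan-1-one F2. Montmorillonite K10 (CH2Cl2, 0 °C to rt) then promotes the [1,3] prenyl shift from oxygen to the adjacent C5, which comes back to the route at 3.

Step 2 (one-step chromenylation of an electron-poor phenol). The ortho C–C bond formation may be sluggish and the aldehyde may undergo acetal exchange. The fallback sets out from 4. It is O-alkylated with 3-chloro-3-methylbut-1-yne (K2CO3, KI, cat. CuI, DMF, 65 °C) to 4-[(2-methylbut-3-yn-2-yl)oxy]benzaldehyde F3. Heating in N,N-diethylaniline at 190 °C gives aryl propargyl Claisen rearrangement to the allenylphenol 4-hydroxy-3-(3-methylbuta-1,2-dien-1-yl)benzaldehyde F4. A 1,5-hydrogen shift converts F4 into the same o-quinone methide 6, which closes as before and comes back to the route at 7.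

**Further compounds**
F1 | step 4 | (±)-7-hydroxy-6-(3-methylbut-2-en-1-yl)-2-(2,2-dimethyl-2H-chromen-6-yl)chroman-4-one (racemate) | CC(C)=CCc1cc2c(cc1O)OC(c1ccc3c(c1)C=CC(C)(C)O3)CC2=O
F2 | step 1 | 1-[2-hydroxy-4-(3-methylbut-2-en-1-yloxy)phenyl]ethan-1-one | CC(=O)c1ccc(OCC=C(C)C)cc1O
F3 | step 2 | 4-[(2-methylbut-3-yn-2-yl)oxy]benzaldehyde | C#CC(C)(C)Oc1ccc(C=O)cc1
F4 | step 2 | 4-hydroxy-3-(3-methylbuta-1,2-dien-1-yl)benzaldehyde | CC(C)=C=Cc1cc(C=O)ccc1O
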